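**Plan**
- Retrosynthesis: the two acetates and the Z head alkene go back to a 2-alkylmaleate (cut between the head alkene carbon and its chain CH2: alkylcopper + dimethyl but-2-ynedioate). The E alkene is cut at its C–CH3 bond and at the CH–CH2 bond on the head side (methylalumination of a terminal alkyne, then oxirane). The alkyne is cut from a 2-(ring)ethyl iodide.
- The ring is cut at both single bonds that flank its alkene, C1–C2 and C3–C4 (ring atoms: C1 = stereogenic CH, C2 = C–CH3, C3 = CH, C4 and C5 = CH2, C6 = C(CH3)2). The feature that allows this: C2=C3 is a propyne unit, C4 is a primary carbon that can carry zinc, and C1 stands β to the second side-chain carbon, which can be an acyl carbon, so C1 is the β-carbon of an enoyl acceptor tethered to C4 through C5–C6.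
- Forward: an acyclic bromo enoyl imide is assembled, the cyclohexene (the only ring) arises in one nickel-catalysed annulation with a silylpropyne, and the chain is then grown linearly outwards from the ring.
- Stereochemistry: ring C1 from the (S)-benzyloxazolidinone auxiliary in the annulation; the E alkene from syn methylalumination; the Z alkene from syn carbocupration.

Key step: step 6

Assumption: the ring CH is read as (S) (CIP order C(CH3)= > C(CH3)2 > side-chain CH2 > H) and the head alkene as Z with the two CH2OAc groups cis; 1, 2, 5, 6, 10 and 22 are taken as stock chemicals.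

**Step 1**
Reactants: 1 ethyl 2-methylpropanoate; 2 1,2-dibromoethane
Product: 3 ethyl 4-bromo-2,2-dimethylbutanoate
Conditions: LiN(i-Pr)2, THF, −78 °C; then 2 (3 equiv), −78 °C to rt
Reagents that add atoms: none
Why: SN2 alkylation of the ester enolate by the excess dibromide should build the quaternary carbon that becomes ring C6.

**Step 2**
Reactants: 3 ethyl 4-bromo-2,2-dimethylbutanoate
Product: 4 4-bromo-2,2-dimethylbutanal
Conditions: i-Bu2AlH (1.1 equiv), CH2Cl2, −78 °C; MeOH, aq. potassium sodium tartrate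
Reagents that add atoms: none
Why: Partial hydride reduction of the hindered ester should stop at the aluminium hemiacetal at −78 °C and release the non-enolisable aldehyde on work-up.

**Step 3**
Reactants: 5 (4S)-4-benzyl-1,3-oxazolidin-2-one; 6 bromoacetyl bromide
Product: 7 (4S)-4-benzyl-3-(bromoacetyl)-1,3-oxazolidin-2-one
Conditions: n-BuLi, THF, −78 °C; then 6, −78 to 0 °C
Reagents that add atoms: none
Why: N-acylation of the lithiated oxazolidinone at the acid bromide should be much faster than substitution at the CH2Br group.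

**Step 4**
Reactants: 7 (4S)-4-benzyl-3-(bromoacetyl)-1,3-oxazolidin-2-one
Product: 8 diethyl {2-[(4S)-4-benzyl-2-oxo-1,3-oxazolidin-3-yl]-2-oxoethyl}phosphonate
Conditions: P(OEt)3, neat, 60 °C
Reagents that add atoms: triethyl phosphite, CCOP(OCC)OCC
Why: Michaelis–Arbuzov reaction of the activated α-bromo imide should give the phosphonate with loss of bromoethane.

**Step 5**
Reactants: 4 4-bromo-2,2-dimethylbutanal; 8 diethyl {2-[(4S)-4-benzyl-2-oxo-1,3-oxazolidin-3-yl]-2-oxoethyl}phosphonate
Product: 9 (4S)-4-benzyl-3-[(2E)-6-bromo-4,4-dimethylhex-2-enoyl]-1,3-oxazolidin-2-one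
Conditions: LiBr, Et3N, THF, rt
Reagents that add atoms: none
Why: Horner–Wadsworth–Emmons olefination with the stabilised phosphonate under mild lithium salt/amine conditions should give the E enoyl imide and leave the primary bromide and the imide intact.

**Step 6**
Reactants: 9 (4S)-4-benzyl-3-[(2E)-6-bromo-4,4-dimethylhex-2-enoyl]-1,3-oxazolidin-2-one; 10 trimethyl(prop-1-yn-1-yl)silane
Product: 13 (4S)-4-benzyl-3-{2-[(1S)-2,6,6-trimethyl-3-(trimethylsilyl)cyclohex-2-en-1-yl]acetyl}-1,3-oxazolidin-2-one, via alkylzinc bromide 11 (not isolated), via zinc enolate 12 (not isolated)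
Conditions: Zn dust, LiCl, THF, 50 °C; then Ni(cod)2 (10 mol%), 10 (3 equiv), THF, 0 °C to rt; aq. NH4Cl
Reagents that add atoms: none
Why: Proposed new method: zerovalent nickel should couple the zinc-chelated enoyl imide and the silylalkyne oxidatively to a nickelacycle in which the enoyl β-carbon (ring C1) is bonded to the methyl-bearing alkyne carbon (C2), the tethered primary alkylzinc should then pass its carbon (C4) to nickel, and C(sp2)–C(sp3) reductive elimination should form C3–C4 and release the zinc enolate and zerovalent nickel, so that both ring bonds arise in one catalytic cycle. The closest known reaction type is the nickel-catalysed three-component alkylative coupling of an enone, an alkyne and an organozinc (also run intramolecularly on alkynyl enones and on unsaturated acyl oxazolidinones); what is new is that the organozinc is tethered to the acceptor, so that the alkyne is annulated in a formal [4+2] sense. The six-membered ring is closed by reductive elimination from a seven-membered nickelacycle, which places the two former alkyne carbons cis and endocyclic. The one new stereocentre (C1) is set in the oxidative coupling: with divalent zinc chelating the two imide carbonyls, the s-cis enoyl group exposes the face opposite the benzyl group of the (S)-oxazolidinone, which should give the (S) centre. The step needs alkyne regiocontrol (the trimethylsilyl group should sit next to nickel, so C1 bonds to the methyl-bearing carbon), alkyl transfer instead of β-hydride loss (phosphine-free nickel), and no direct conjugate transfer of the alkyl group (a four-membered ring cannot form and the β-carbon is neopentyl-like).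

**Step 7**
Reactants: 13 (4S)-4-benzyl-3-{2-[(1S)-2,6,6-trimethyl-3-(trimethylsilyl)cyclohex-2-en-1-yl]acetyl}-1,3-oxazolidin-2-one
Product: 14 (4S)-4-benzyl-3-{2-[(1S)-2,6,6-trimethylcyclohex-2-en-1-yl]acetyl}-1,3-oxazolidin-2-one
Conditions: CF3CO2H, CH2Cl2, 0 °C
Reagents that add atoms: none
Why: Electrophilic ipso-protodesilylation of the vinylsilane through the β-silyl cation should remove the helper silyl group with the alkene kept at C2=C3.

**Step 8**
Reactants: 14 (4S)-4-benzyl-3-{2-[(1S)-2,6,6-trimethylcyclohex-2-en-1-yl]acetyl}-1,3-oxazolidin-2-one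
Product: 15 2-[(1S)-2,6,6-trimethylcyclohex-2-en-1-yl]ethan-1-ol
Conditions: LiBH4, H2O (1 equiv), Et2O, 0 °C
Reagents that add atoms: none
Why: Reductive cleavage of the N-acyl oxazolidinone should give the primary alcohol and return auxiliary 5, with the stereocentre (β to the carbonyl) and the alkene untouched.

**Step 9**
Reactants: 15 2-[(1S)-2,6,6-trimethylcyclohex-2-en-1-yl]ethan-1-ol
Product: 16 (6S)-6-(2-iodoethyl)-1,5,5-trimethylcyclohex-1-ene
Conditions: I2, PPh3, imidazole, CH2Cl2, 0 °C to rt
Reagents that add atoms: iodine, II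
Why: Appel-type iodination of the primary alcohol through the alkoxyphosphonium salt.

**Step 10**
Reactants: 16 (6S)-6-(2-iodoethyl)-1,5,5-trimethylcyclohex-1-ene
Product: 17 (6S)-6-(but-3-yn-1-yl)-1,5,5-trimethylcyclohex-1-ene
Conditions: LiC≡CH·H2NCH2CH2NH2, DMSO, rt
Reagents that add atoms: lithium acetylide ethane-1,2-diamine complex, [Li+].[C-]#C.NCCN
Why: SN2 alkynylation of the unhindered primary iodide by lithium acetylide in a dipolar aprotic solvent.

**Step 11**
Reactants: 17 (6S)-6-(but-3-yn-1-yl)-1,5,5-trimethylcyclohex-1-ene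
Product: 20 (3E)-4-methyl-6-[(1S)-2,6,6-trimethylcyclohex-2-en-1-yl]hex-3-en-1-ol, via alkenylalane 18 (not isolated), via lithium alanate 19 (not isolated)
Conditions: AlMe3, Cp2ZrCl2 (cat.), CH2Cl2, rt; volatiles removed; n-BuLi, hexane, −78 °C; oxirane, THF, −78 °C to rt
Reagents that add atoms: trimethylaluminium, C[Al](C)C; oxirane, C1CO1
Why: Zirconocene-catalysed syn methylalumination of the terminal alkyne places CH3 and Al cis, which fixes the E trisubstituted alkene, and the derived alkenyl alanate should open oxirane with retention at the alkenyl carbon.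

**Step 12**
Reactants: 20 (3E)-4-methyl-6-[(1S)-2,6,6-trimethylcyclohex-2-en-1-yl]hex-3-en-1-ol
Product: 21 (6S)-6-[(3E)-6-iodo-3-methylhex-3-en-1-yl]-1,5,5-trimethylcyclohex-1-ene
Conditions: I2, PPh3, imidazole, CH2Cl2, 0 °C
Reagents that add atoms: iodine, II
Why: Appel-type iodination of the primary homoallylic alcohol under neutral conditions that do not touch the alkenes.

**Step 13**
Reactants: 21 (6S)-6-[(3E)-6-iodo-3-methylhex-3-en-1-yl]-1,5,5-trimethylcyclohex-1-ene; 22 dimethyl but-2-ynedioate
Product: 26 dimethyl (2Z)-2-{(3E)-4-methyl-6-[(1S)-2,6,6-trimethylcyclohex-2-en-1-yl]hex-3-en-1-yl}but-2-enedioate, via alkyllithium 23 (not isolated), via alkylcopper 24 (not isolated), via alkenylcopper 25 (not isolated)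
Conditions: t-BuLi (2 equiv), Et2O, −78 °C; CuBr·SMe2, THF, −78 to −40 °C; 22, −78 °C; aq. NH4Cl at −78 °C
Reagents that add atoms: none
Why: Iodine–lithium exchange, transmetalation to copper and syn carbocupration of the acetylenic diester at −78 °C place the alkyl group and copper cis, and protonation with retention should give the maleate (Z) geometry.

**Step 14**
Reactants: 26 dimethyl (2Z)-2-{(3E)-4-methyl-6-[(1S)-2,6,6-trimethylcyclohex-2-en-1-yl]hex-3-en-1-yl}but-2-enedioate
Product: 27 (2Z)-2-{(3E)-4-methyl-6-[(1S)-2,6,6-trimethylcyclohex-2-en-1-yl]hex-3-en-1-yl}but-2-ene-1,4-diol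
Conditions: i-Bu2AlH (5 equiv), CH2Cl2, −78 to 0 °C; aq. potassium sodium tartrate
Reagents that add atoms: none
Why: 1,2-Reduction of both conjugated esters by excess aluminium hydride should give the Z ene-diol without reducing or isomerising the alkenes.

**Step 15**
Reactants: 27 (2Z)-2-{(3E)-4-methyl-6-[(1S)-2,6,6-trimethylcyclohex-2-en-1-yl]hex-3-en-1-yl}but-2-ene-1,4-diol
Product: 28 (2Z)-2-{(3E)-4-methyl-6-[(1S)-2,6,6-trimethylcyclohex-2-en-1-yl]hex-3-en-1-yl}but-2-ene-1,4-diyl diacetate
Conditions: Ac2O, pyridine, DMAP (cat.), CH2Cl2, rt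
Reagents that add atoms: acetic anhydride, CC(=O)OC(C)=O
Why: DMAP-catalysed acetylation of the two primary allylic alcohols should give the target.

**Compound list**
1 | ethyl 2-methylpropanoate | CCOC(=O)C(C)C | starting material
2 | 1,2-dibromoethane | BrCCBr | starting material
3 | ethyl 4-bromo-2,2-dimethylbutanoate | CCOC(=O)C(C)(C)CCBr | intermediate
4 | 4-bromo-2,2-dimethylbutanal | O=CC(C)(C)CCBr | intermediate
5 | (4S)-4-benzyl-1,3-oxazolidin-2-one | O=C1N[C@@H](Cc2ccccc2)CO1 | starting material
6 | bromoacetyl bromide | BrCC(Br)=O | starting material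
7 | (4S)-4-benzyl-3-(bromoacetyl)-1,3-oxazolidin-2-one | O=C(CBr)N1[C@@H](Cc2ccccc2)COC1=O | intermediate
8 | diethyl {2-[(4S)-4-benzyl-2-oxo-1,3-oxazolidin-3-yl]-2-oxoethyl}phosphonate | CCOP(=O)(CC(=O)N1[C@@H](Cc2ccccc2)COC1=O)OCC | intermediate
9 | (4S)-4-benzyl-3-[(2E)-6-bromo-4,4-dimethylhex-2-enoyl]-1,3-oxazolidin-2-one | O=C(/C=C/C(C)(C)CCBr)N1[C@@H](Cc2ccccc2)COC1=O | intermediate
10 | trimethyl(prop-1-yn-1-yl)silane | CC#C[Si](C)(C)C | starting material
11 | {(4E)-6-[(4S)-4-benzyl-2-oxo-1,3-oxazolidin-3-yl]-3,3-dimethyl-6-oxohex-4-en-1-yl}zinc bromide (not isolated) | O=C(/C=C/C(C)(C)CC[Zn]Br)N1[C@@H](Cc2ccccc2)COC1=O | intermediate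
12 | bromozinc (Z)-enolate of 13 (not isolated) | Br[Zn]O/C(=C\[C@@H]1C(C)=C([Si](C)(C)C)CCC1(C)C)N2[C@@H](Cc3ccccc3)COC2=O | intermediate
13 | (4S)-4-benzyl-3-{2-[(1S)-2,6,6-trimethyl-3-(trimethylsilyl)cyclohex-2-en-1-yl]acetyl}-1,3-oxazolidin-2-one | O=C(C[C@@H]1C(C)=C([Si](C)(C)C)CCC1(C)C)N2[C@@H](Cc3ccccc3)COC2=O | intermediate
14 | (4S)-4-benzyl-3-{2-[(1S)-2,6,6-trimethylcyclohex-2-en-1-yl]acetyl}-1,3-oxazolidin-2-one | O=C(C[C@@H]1C(C)=CCCC1(C)C)N2[C@@H](Cc3ccccc3)COC2=O | intermediate
15 | 2-[(1S)-2,6,6-trimethylcyclohex-2-en-1-yl]ethan-1-ol | OCC[C@@H]1C(C)=CCCC1(C)C | intermediate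
16 | (6S)-6-(2-iodoethyl)-1,5,5-trimethylcyclohex-1-ene | ICC[C@@H]1C(C)=CCCC1(C)C | intermediate
17 | (6S)-6-(but-3-yn-1-yl)-1,5,5-trimethylcyclohex-1-ene | C#CCC[C@@H]1C(C)=CCCC1(C)C | intermediate
18 | dimethyl{(1E)-2-methyl-4-[(1S)-2,6,6-trimethylcyclohex-2-en-1-yl]but-1-en-1-yl}alane (not isolated) | C[Al](C)/C=C(\C)CC[C@@H]1C(C)=CCCC1(C)C | intermediate
19 | lithium butyl(dimethyl){(1E)-2-methyl-4-[(1S)-2,6,6-trimethylcyclohex-2-en-1-yl]but-1-en-1-yl}alanate (not isolated) | [Li+].CCCC[Al-](C)(C)/C=C(\C)CC[C@@H]1C(C)=CCCC1(C)C | intermediate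
20 | (3E)-4-methyl-6-[(1S)-2,6,6-trimethylcyclohex-2-en-1-yl]hex-3-en-1-ol | OCC/C=C(\C)CC[C@@H]1C(C)=CCCC1(C)C | intermediate
21 | (6S)-6-[(3E)-6-iodo-3-methylhex-3-en-1-yl]-1,5,5-trimethylcyclohex-1-ene | ICC/C=C(\C)CC[C@@H]1C(C)=CCCC1(C)C | intermediate
22 | dimethyl but-2-ynedioate | COC(=O)C#CC(=O)OC | starting material
23 | {(3E)-4-methyl-6-[(1S)-2,6,6-trimethylcyclohex-2-en-1-yl]hex-3-en-1-yl}lithium (not isolated) | [Li]CC/C=C(\C)CC[C@@H]1C(C)=CCCC1(C)C | intermediate
24 | {(3E)-4-methyl-6-[(1S)-2,6,6-trimethylcyclohex-2-en-1-yl]hex-3-en-1-yl}copper (not isolated) | [Cu]CC/C=C(\C)CC[C@@H]1C(C)=CCCC1(C)C | intermediate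
25 | alkenylcopper syn adduct of 24 and 22 (not isolated) | [Cu]/C(C(=O)OC)=C(\CC/C=C(\C)CC[C@@H]1C(C)=CCCC1(C)C)C(=O)OC | intermediate
26 | dimethyl (2Z)-2-{(3E)-4-methyl-6-[(1S)-2,6,6-trimethylcyclohex-2-en-1-yl]hex-3-en-1-yl}but-2-enedioate | COC(=O)/C=C(/CC/C=C(\C)CC[C@@H]1C(C)=CCCC1(C)C)C(=O)OC | intermediate
27 | (2Z)-2-{(3E)-4-methyl-6-[(1S)-2,6,6-trimethylcyclohex-2-en-1-yl]hex-3-en-1-yl}but-2-ene-1,4-diol | OC/C=C(/CC/C=C(\C)CC[C@@H]1C(C)=CCCC1(C)C)CO | intermediate
28 | (2Z)-2-{(3E)-4-methyl-6-[(1S)-2,6,6-trimethylcyclohex-2-en-1-yl]hex-3-en-1-yl}but-2-ene-1,4-diyl diacetate | CC(=O)OC/C=C(/CC/C=C(\C)CC[C@@H]1C(C)=CCCC1(C)C)COC(C)=O | target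

**Totals and risks**
Total step count: 15. Longest linear sequence: 13 steps (steps 1, 2 and 5 to 15).

Steps most likely to fail:

1. Step 6 (proposed new method). The alkyl group may be lost by β-hydride elimination at nickel, so that the alkyne is coupled reductively without ring closure. The alkyne may oligomerise, the alkyne may insert with the opposite regiochemistry, or the oxidative coupling may show poor facial selectivity at the crowded β-carbon. The fallback uses known chemistry, sets out from 1 and comes back at 14, so that step 7 is not needed either. Enolate alkylation of 1 with 4-bromobut-1-ene should give ethyl 2,2-dimethylhex-5-enoate F1. Reduction with i-Bu2AlH at −78 °C should give 2,2-dimethylhex-5-enal F2. Horner–Wadsworth–Emmons olefination with 8 (LiBr, Et3N) should give (4S)-4-benzyl-3-[(2E)-4,4-dimethylocta-2,7-dienoyl]-1,3-oxazolidin-2-one F3. Conjugate addition of CH2=C(CH3)MgBr mediated by CuBr·SMe2 (THF, −78 to −20 °C), on the face opposite the benzyl group of the chelated imide, should give (4S)-4-benzyl-3-[(3R)-4,4-dimethyl-3-(prop-1-en-2-yl)oct-7-enoyl]-1,3-oxazolidin-2-one F4. Ring-closing metathesis with the second-generation Grubbs catalyst (CH2Cl2, 40 °C) should then close the trisubstituted cyclohexene and give 14.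

2. Step 7. Acid may move the ring double bond to the tetrasubstituted position, or the β-silyl cation may lose the proton at C1 and so erode the stereocentre; the hindered vinylsilane may also react incompletely. The fallback sets out from 13 and comes back at 14. Ipso-iododesilylation with N-iodosuccinimide (MeCN, 0 °C) should give (4S)-4-benzyl-3-{2-[(1S)-3-iodo-2,6,6-trimethylcyclohex-2-en-1-yl]acetyl}-1,3-oxazolidin-2-one F5, and radical reduction with Bu3SnH and AIBN (toluene, 80 °C) should replace iodine by hydrogen without moving the alkene.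

3. Step 13. The alkenylcopper may isomerise on warming and erode the Z geometry, and the exchange may be spoiled by Wurtz coupling or incomplete transmetalation. The fallback sets out from 21 and comes back at 26. Iodine–lithium exchange to 23 followed by B-methoxy-9-borabicyclo[3.3.1]nonane should give the lithium B-alkyl-B-methoxy borinate F6, and Suzuki–Miyaura coupling with dimethyl bromomaleate (Pd(dppf)Cl2, AsPh3, Cs2CO3, DMF–THF–H2O, rt) should give 26 with retention of the cis diester geometry.

**Further compounds**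
F1 | step 6 | ethyl 2,2-dimethylhex-5-enoate | CCOC(=O)C(C)(C)CCC=C
F2 | step 6 | 2,2-dimethylhex-5-enal | O=CC(C)(C)CCC=C
F3 | step 6 | (4S)-4-benzyl-3-[(2E)-4,4-dimethylocta-2,7-dienoyl]-1,3-oxazolidin-2-one | O=C(/C=C/C(C)(C)CCC=C)N1[C@@H](Cc2ccccc2)COC1=O
F4 | step 6 | (4S)-4-benzyl-3-[(3R)-4,4-dimethyl-3-(prop-1-en-2-yl)oct-7-enoyl]-1,3-oxazolidin-2-one | O=C(C[C@@H](C(C)(C)CCC=C)C(C)=C)N1[C@@H](Cc2ccccc2)COC1=O
F5 | step 7 | (4S)-4-benzyl-3-{2-[(1S)-3-iodo-2,6,6-trimethylcyclohex-2-en-1-yl]acetyl}-1,3-oxazolidin-2-one | O=C(C[C@@H]1C(C)=C(I)CCC1(C)C)N2[C@@H](Cc3ccccc3)COC2=O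
F6 | step 13 | lithium 9-methoxy-9-{(3E)-4-methyl-6-[(1S)-2,6,6-trimethylcyclohex-2-en-1-yl]hex-3-en-1-yl}-9-boranuidabicyclo[3.3.1]nonane | [Li+].CO[B-]1(CC/C=C(\C)CC[C@@H]3C(C)=CCCC3(C)C)C2CCCC1CCC2
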